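The route rests on cutting the C1–C5 bond shared by the five- and seven-membered rings of a cis-fused guaianolide. A C10 aldehyde enolate pushes through that bond into a spiro C4–C15 oxirane (enolate–epoxide Grob fragmentation). In one operation this merges the two rings into the ten-membered ring and releases both ring-cis trisubstituted alkenes, C1=C10 bearing the C14 aldehyde and C4=C5 bearing the C15 carbinol, 1,5-related across C2–C3, at their final oxidation levels. The precursor is a 4,15-epoxy-14-oxo-cis-guaian-12,6-olide already carrying the α-methylene lactone and the 8β-isovalerate. It is built from cyclopentenone by alkyne photocycloaddition, sulfoximine resolution, cyclobutene ethenolysis and two allylations.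

Key step: step 14

Remark (numbering): guaiane/germacrane atom numbers C1–C15 are used for all intermediates; α is the face of H1, H5 and H7.
Remark (assumption on C8): the indium-mediated ring closure of step 10 is taken to give the 8β-carbinol directly, because a closed six-membered allylindium transition state puts O8 gauche to C10, the axial β position on the chair fixed by the trans-lactone; the ester is therefore attached with retention, and an invertive esterification is kept as fallback for the 8α-epimer.
Remark (chirality): compound 3 is racemic and drawn as the enantiomer carried on; all compounds from 6 onward are single enantiomers.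

Step 1
Reactants: 1 cyclopent-2-en-1-one; 2 prop-2-yn-1-yl benzoate
Product: 3 rac-cis-6-(benzoyloxymethyl)bicyclo[3.2.0]hept-6-en-2-one (ring-fusion hydrogens cis)
Conditions: hν (Hg lamp, uranium-glass filter, λ > 330 nm), 2 in excess, CH2Cl2, −20 °C, stopped before full conversion
Reagents that add atoms: none
Why: Enone–alkyne [2+2] photocycloaddition: the excited enone should add the terminal alkyne head-to-tail (substituted alkyne carbon to the enone β-carbon, forming C5–C6 and C1–C10), the four-membered ring can only fuse cis so H1 and H5 end cis (racemic), the long-wavelength filter limits the secondary 1,3-acyl shift of the β,γ-unsaturated ketone, and the head-to-head isomer is removed by chromatography.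

Step 2
Reactants: 3 rac-cis-6-(benzoyloxymethyl)bicyclo[3.2.0]hept-6-en-2-one; 4 (S)-N,S-dimethyl-S-phenylsulfoximine
Product: 6 6-(benzoyloxymethyl)-2-[(N-methyl-S-phenylsulfonimidoyl)methyl]bicyclo[3.2.0]hept-6-en-2-ol (hydroxyl on the cyclobutene face; CH2S on the convex face; S at sulfur; single diastereomer), via lithiated sulfoximine 5 (not isolated)
Conditions: 4, n-BuLi, THF, −78 °C; then 3, −78 °C; aq NH4Cl; separation of the two diastereomeric carbinols on SiO2
Reagents that add atoms: none
Why: 1,2-Addition of an α-lithiated sulfoximine to a ketone, used as a resolution: the carbanion should attack C4 from the convex face anti to the cyclobutene, placing the new hydroxyl on the cyclobutene face, and because 4 is one enantiomer the adducts of the two enantiomers of 3 are diastereomers separable on silica (the required one to be assigned by crystallography); at −78 °C ketone addition should outrun attack on the benzoate.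

Step 3
Reactants: 6 the sulfoximine carbinol
Product: 8 6-(benzoyloxymethyl)spiro[bicyclo[3.2.0]hept-6-ene-2,2'-oxirane] (4,15-epoxide; oxirane oxygen on the cyclobutene face), via aminosulfoxonium salt 7 (not isolated)
Conditions: Me3OBF4, CH2Cl2, 0 °C to rt; then NaH, THF, 0 °C
Reagents that add atoms: none
Why: Sulfoximine-to-oxirane conversion: N-methylation makes an aminosulfoxonium nucleofuge and the C4 alkoxide displaces it at the CH2 carbon (3-exo-tet SN2), which becomes C15, so the C4–O bond is retained and the oxirane oxygen stays on the cyclobutene face, syn to C6.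

Step 4
Reactants: 8 the spiro-oxirane cyclobutene; 9 ethene
Product: 10 cis-4-ethenyl-5-[3-(benzoyloxy)prop-1-en-2-yl]-1-oxaspiro[2.4]heptane (oxirane oxygen cis to the ethenyl group)
Conditions: ethene (1 atm), second-generation Grubbs catalyst RuCl2(=CHPh)(H2IMes)(PCy3) (5 mol%), CH2Cl2, rt
Reagents that add atoms: none
Why: Ring-opening metathesis (ethenolysis): release of cyclobutene strain drives cleavage of C6=C10 and ethene caps both carbenes, giving the C5 vinyl group and the C10=C14 methylene without touching C1, C4 or C5, while the oxirane and benzoate are inert to the ruthenium carbene.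

Step 5
Reactants: 10 the vinyl/methylene diene
Product: 12 cis-5-[3-(benzoyloxy)prop-1-en-2-yl]-1-oxaspiro[2.4]heptane-4-carbaldehyde (C6 aldehyde; oxirane oxygen cis to the formyl group), via vicinal diol 11 (not isolated)
Conditions: OsO4 (2 mol%), NMO, acetone/H2O, 0 °C, to partial conversion; then NaIO4, THF/pH 7 buffer, 0 °C; used crude
Reagents that add atoms: osmium tetroxide, O=[Os](=O)(=O)=O; N-methylmorpholine N-oxide, C[N+]1([O-])CCOCC1
Why: Catalytic osmium dihydroxylation followed by periodate glycol cleavage: electrophilic OsO4 should prefer the monosubstituted vinyl group over the 1,1-disubstituted alkene, which is inductively deactivated by its allylic benzoate, and neutral cleavage at 0 °C should avoid epimerisation at C5 and β-opening of the oxirane; no stereocentre is created.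

Step 6
Reactants: 13 3-methylfuran-2(5H)-one
Product: 14 3-(bromomethyl)furan-2(5H)-one
Conditions: NBS, (PhCO2)2 (cat.), PhCF3, reflux
Reagents that add atoms: N-bromosuccinimide, O=C1CCC(=O)N1Br
Why: Wohl–Ziegler bromination: hydrogen abstraction from the allylic methyl group gives a radical stabilised by the butenolide π-system, which is brominated at the exocyclic carbon.

Step 7
Reactants: 12 the C6 aldehyde; 14 3-(bromomethyl)furan-2(5H)-one
Product: 16 anti adduct 3-methylene-4-[hydroxy(cyclopentyl)methyl]dihydrofuran-2(3H)-one (carbinol carbon = C6; cyclopentyl = the spiro-oxirane ring of 12; lactone oxygen still on C8), via allylzinc bromide 15 (not isolated)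
Conditions: Zn dust (activated), THF, 0 °C to rt; aq NH4Cl
Reagents that add atoms: none
Why: Zinc Barbier allylation through a six-membered chair (Zimmerman–Traxler) transition state: the butenolide-derived allylzinc attacks through its ring γ-carbon (C7), forming C6–C7, and its ring-locked E-type geometry gives the anti adduct (C7), while the aldehyde should react in the rotamer that holds its oxygen over the oxirane (zinc bridging the carbonyl and the syn oxirane oxygen) so that attack comes from the H5 side, anti to the C1 substituent, which sets C6.

Step 8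
Reactants: 16 the Barbier adduct
Product: 17 trans-4-(hydroxymethyl)-3-methylene-5-(cyclopentyl)dihydrofuran-2(3H)-one (6,12-lactone with free C8 hydroxymethyl; H6 and H7 trans)
Conditions: DBU (0.1 equiv), CH2Cl2, 0 °C
Reagents that add atoms: none
Why: Base-catalysed translactonisation (intramolecular transesterification): the C6 oxygen attacks the lactone carbonyl in a 5-exo mode and the trans-β,γ-disubstituted γ-lactone with a free primary C8 alcohol should be the thermodynamic product; C6 and C7 are not touched, so the anti adduct becomes the trans lactone.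

Step 9
Reactants: 17 the C8 alcohol
Product: 18 the corresponding C8 aldehyde (trans-4-formyl-3-methylene lactone)
Conditions: Dess–Martin periodinane, NaHCO3, CH2Cl2, 0 °C; filtered and used at once
Reagents that add atoms: none
Why: Dess–Martin oxidation under bicarbonate buffer gives the aldehyde without acid or base strong enough to epimerise C7, move the exocyclic alkene into the lactone ring or open the oxirane.

Step 10
Reactants: 18 the C8 aldehyde
Product: 20 4β,15-epoxy-8β-hydroxy-1αH,5αH-guaia-10(14),11(13)-dien-12,6α-olide (cis-fused five/seven rings; trans lactone), via allylindium species 19 (not isolated)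
Conditions: Pd(PPh3)4 (5 mol%), InI (2 equiv), THF (0.01 M), rt; pH 7 buffer
Reagents that add atoms: none
Why: Palladium-catalysed umpolung allylation (zerovalent palladium adds oxidatively to the allylic benzoate, monovalent indium converts the π-allyl into a nucleophilic allylindium, which adds intramolecularly to the aldehyde): the two CH2 termini of the 2-substituted allyl unit are equivalent, so attack on C8 closes the seven-membered ring with an exocyclic methylene at C10, and the closed six-membered transition state with indium on O8 forces that oxygen gauche to C10, the axial β position of the chair fixed by trans-diaxial H6 and H7, with attack anti to C11 (Felkin–Anh), which should set C8 as the 8β-carbinol.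

Step 11
Reactants: 20 the 8β-carbinol; 21 3-methylbutanoic (isovaleric) acid
Product: 22 4β,15-epoxy-8β-(3-methylbutanoyloxy)-1αH,5αH-guaia-10(14),11(13)-dien-12,6α-olide
Conditions: 21, DCC, DMAP (cat.), CH2Cl2, 0 °C to rt
Reagents that add atoms: none
Why: Steglich esterification: the carbodiimide-activated acid acylates the C8 hydroxyl through the acylpyridinium and the C8–O bond is not broken, so the 8β configuration is retained.

Step 12
Reactants: 22 the 8β-isovalerate
Product: 24 4β,15-epoxy-14-hydroxy-8β-(3-methylbutanoyloxy)-1αH,5αH,10αH-guai-11(13)-en-12,6α-olide, via B-alkyl-9-BBN adduct 23 (not isolated)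
Conditions: 9-BBN, THF, 0 °C to rt; then NaBO3·4H2O, THF/H2O, rt
Reagents that add atoms: sodium perborate, [Na+].[Na+].O[B-]1(O)OO[B-](O)(O)OO1
Why: Hydroboration–oxidation: 9-BBN should add anti-Markovnikov to the electron-rich, unhindered exocyclic C10=C14 alkene and leave the electron-poor conjugated methylene lactone, the esters and the oxirane, and mild perborate oxidation gives the primary C14 alcohol; boron should come from the convex α face (H10 α), but either C10 epimer serves because this centre is erased in step 14.

Step 13
Reactants: 24 the C14 alcohol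
Product: 25 4β,15-epoxy-14-oxo-8β-(3-methylbutanoyloxy)-1αH,5αH,10αH-guai-11(13)-en-12,6α-olide (key precursor)
Conditions: Dess–Martin periodinane, NaHCO3, CH2Cl2, 0 °C
Reagents that add atoms: none
Why: Dess–Martin oxidation under bicarbonate buffer gives the C14 aldehyde without enolisation, so the fragmentation substrate is reached under neutral conditions.

Step 14
Reactants: 25 the 4,15-epoxy-14-oxo-cis-guaianolide
Product: 28 target CNP0345200.3 (6R,7R,8R)-15-hydroxy-8-(3-methylbutanoyloxy)-14-oxogermacra-1(10),4,11(13)-trien-12,6-olide (both ring alkenes ring-cis; CIP 1(10)E,4E), via lithium enolate 26 (not isolated), via lithium alkoxide 27 (not isolated)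
Conditions: LiN(SiMe3)2 (1.05 equiv), THF, −78 to −40 °C; AcOH, −78 °C
Reagents that add atoms: none
Why: Proposed new method: LiN(SiMe3)2 removes H10, the only aldehyde α-proton and by far the most acidic site, and the π-electrons of enolate 26 flow through the C1–C5 σ-bond into the C4–O bond of the lithium-activated oxirane, so that C10=C1 and C4=C5 form while C1–C5 and C4–O break in a five-centre Grob-type 1,4-fragmentation driven by oxirane strain and enal conjugation. The closest known reaction types are the enolate-assisted 1,4-fragmentation of γ-sulfonyloxy aldehydes in decalins, which gives germacradienals, and alkoxide-triggered epoxy alcohol fragmentations in which an oxirane is the nucleofuge; a sulfonate cannot serve here because the nucleofugal carbon C4 is fully substituted. No ring is closed by bond formation: the ten-membered ring arises only from scission of the bond shared by the five- and seven-membered rings, so no macrocyclisation entropy or transannular strain is paid in a closing step. No stereocentre is created (C1, C4, C5 and C10 are erased); instead the two alkene geometries are set, C4=C5 by the oxirane oxygen lying syn to C6 and roughly antiperiplanar to C1–C5 (C3 ends cis to C6), and C1=C10 by allylic strain in the enolate, which keeps H1 in plane beside C14 (C2 ends cis to C9, the thermodynamic enal geometry). The step needs enolisation in preference to attack on the lactone, ester or enoate (bulky amide base, large acidity gap) and fragmentation in preference to C-alkylation or Michael addition (the spiro geometry holds C15 on the face opposite C10 and the trans lactone keeps C13 away), and the cold acetic acid quench protonates alkoxide 27 before it can add to the enal.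

Compound list
1 | cyclopent-2-en-1-one | O=C1C=CCC1 | starting material
2 | prop-2-yn-1-yl benzoate | C#CCOC(=O)c1ccccc1 | starting material
3 | rac-cis-6-(benzoyloxymethyl)bicyclo[3.2.0]hept-6-en-2-one (drawn as the enantiomer carried on) | O=C1CC[C@@H]2[C@H]1C=C2COC(=O)c1ccccc1 | intermediate
4 | (S)-N,S-dimethyl-S-phenylsulfoximine | CN=[S@@](C)(=O)c1ccccc1 | starting material
5 | (S)-S-(lithiomethyl)-N-methyl-S-phenylsulfoximine | CN=[S@@](C[Li])(=O)c1ccccc1 | intermediate
6 | sulfoximine carbinol, hydroxyl on the cyclobutene face, (S) at sulfur | CN=[S@@](C[C@]1(O)CC[C@@H]2[C@H]1C=C2COC(=O)c1ccccc1)(=O)c1ccccc1 | intermediate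
7 | (dimethylamino)oxosulfonium tetrafluoroborate of 6 | CN(C)[S@@+](C[C@]1(O)CC[C@@H]2[C@H]1C=C2COC(=O)c1ccccc1)(=O)c1ccccc1.F[B-](F)(F)F | intermediate
8 | 6-(benzoyloxymethyl)spiro[bicyclo[3.2.0]hept-6-ene-2,2'-oxirane], oxirane oxygen on the cyclobutene face | C1O[C@]12CC[C@@H]3[C@H]2C=C3COC(=O)c1ccccc1 | intermediate
9 | ethene | C=C | starting material
10 | cis-4-ethenyl-5-[3-(benzoyloxy)prop-1-en-2-yl]-1-oxaspiro[2.4]heptane | C1O[C@]12CC[C@@H](C(=C)COC(=O)c3ccccc3)[C@H]2C=C | intermediate
11 | 1,2-diol from the ethenyl group of 10 (both epimers at the new carbinol) | C1O[C@]12CC[C@@H](C(=C)COC(=O)c3ccccc3)[C@H]2C(O)CO | intermediate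
12 | cis-5-[3-(benzoyloxy)prop-1-en-2-yl]-1-oxaspiro[2.4]heptane-4-carbaldehyde (C6 aldehyde) | C1O[C@]12CC[C@@H](C(=C)COC(=O)c3ccccc3)[C@H]2C=O | intermediate
13 | 3-methylfuran-2(5H)-one | CC1=CCOC1=O | starting material
14 | 3-(bromomethyl)furan-2(5H)-one | BrCC1=CCOC1=O | intermediate
15 | [(2-oxo-2,5-dihydrofuran-3-yl)methyl]zinc bromide | Br[Zn]CC1=CCOC1=O | intermediate
16 | anti Barbier adduct, C6 carbinol, lactone oxygen on C8 | C=C1C(=O)OC[C@@H]1[C@H](O)[C@H]2[C@]3(CO3)CC[C@H]2C(=C)COC(=O)c2ccccc2 | intermediate
17 | trans 6,12-lactone with free C8 hydroxymethyl | C=C1C(=O)O[C@H]([C@H]2[C@]3(CO3)CC[C@H]2C(=C)COC(=O)c2ccccc2)[C@H]1CO | intermediate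
18 | C8 aldehyde of 17 | C=C1C(=O)O[C@H]([C@H]2[C@]3(CO3)CC[C@H]2C(=C)COC(=O)c2ccccc2)[C@H]1C=O | intermediate
19 | allylindium iodide benzoate derived from 18 | C=C1C(=O)O[C@H]([C@H]2[C@]3(CO3)CC[C@H]2C(=C)C[In](I)OC(=O)c2ccccc2)[C@H]1C=O | intermediate
20 | 4β,15-epoxy-8β-hydroxy-1αH,5αH-guaia-10(14),11(13)-dien-12,6α-olide | C=C1C(=O)O[C@@H]2[C@H]3[C@]4(CO4)CC[C@H]3C(=C)C[C@@H](O)[C@@H]12 | intermediate
21 | 3-methylbutanoic (isovaleric) acid | CC(C)CC(=O)O | starting material
22 | 8β-(3-methylbutanoyloxy) ester of 20 | C=C1C(=O)O[C@@H]2[C@H]3[C@]4(CO4)CC[C@H]3C(=C)C[C@@H](OC(=O)CC(C)C)[C@@H]12 | intermediate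
23 | B-(C14-alkyl)-9-borabicyclo[3.3.1]nonane from 22 | C=C1C(=O)O[C@@H]2[C@H]3[C@]4(CO4)CC[C@H]3[C@@H](CB5C6CCCC5CCC6)C[C@@H](OC(=O)CC(C)C)[C@@H]12 | intermediate
24 | 14-hydroxy compound (10αH drawn; either C10 epimer serves) | C=C1C(=O)O[C@@H]2[C@H]3[C@]4(CO4)CC[C@H]3[C@@H](CO)C[C@@H](OC(=O)CC(C)C)[C@@H]12 | intermediate
25 | 4β,15-epoxy-14-oxo-8β-(3-methylbutanoyloxy)-cis-guai-11(13)-en-12,6α-olide (key precursor) | C=C1C(=O)O[C@@H]2[C@H]3[C@]4(CO4)CC[C@H]3[C@@H](C=O)C[C@@H](OC(=O)CC(C)C)[C@@H]12 | intermediate
26 | lithium C10 enolate of 25 | C=C1C(=O)O[C@@H]2[C@H]3[C@]4(CO4)CC[C@H]3C(=CO[Li])C[C@@H](OC(=O)CC(C)C)[C@@H]12 | intermediate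
27 | lithium C15 alkoxide of the target | C=C1C(=O)O[C@@H]2/C=C(/CO[Li])CC/C=C(/C=O)C[C@@H](OC(=O)CC(C)C)[C@@H]12 | intermediate
28 | CNP0345200.3 | C=C1C(=O)O[C@@H]2/C=C(/CO)CC/C=C(/C=O)C[C@@H](OC(=O)CC(C)C)[C@@H]12 | target

Total step count: 14. Longest linear sequence: 13 steps (steps 1–5 and 7–14, from 1 to 28); step 6 is a one-step side branch.

Steps most likely to fail

1. Step 14 (the step proposed as new). The enolate may fail to fragment if the C1–C5 bond cannot align with both the enolate π-system and the C4–O bond, it may be consumed by proton transfer or aldol pathways, and the released alkoxide may add to the enal before the quench. The fallback uses known chemistry only and closes the ring by olefin metathesis instead of ring-fusion scission; it sets out from compound 14 and comes back at compound 28. Commercial 4-(tert-butyldimethylsilyloxy)but-2-yn-1-ol is trans-hydroaluminated and iodinated (NaAlH2(OCH2CH2OMe)2, then I2) to (Z)-4-(tert-butyldimethylsilyloxy)-3-iodobut-2-en-1-ol F1. Negishi coupling with but-3-enylzinc bromide (Pd(PPh3)4) gives the dienol F2, and MnO2 gives the enal F3, in which the butenyl chain (C3) is cis to the formyl carbon (C6). Zinc allylation of F3 with 14 and translactonisation, as in steps 7 and 8, give the racemic trans-lactone alcohol, which is resolved on a chiral stationary phase to the lactone alcohol F4. Dess–Martin oxidation gives the aldehyde F5, Barbier addition of 3-chloro-2-(chloromethyl)prop-1-ene (Zn, THF/aq NH4Cl) gives the Felkin–Anh carbinol F6, and Steglich esterification with 21 gives the isovalerate F7. Ring-closing metathesis at high dilution (second-generation Hoveyda–Grubbs catalyst RuCl2(H2IMes)(=CH-C6H4-2-OiPr), toluene, 80 °C) joins C1 and C10 to the ten-membered allylic chloride F8. Kornblum-type oxidation (pyridine N-oxide, Ag2O) gives the silyl-protected enal F9, and HF·pyridine removes the silyl ether to deliver 28.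

2. Step 10. The carbonyl may be attacked on its other face, giving the 8α-carbinol or an epimer mixture, and the labile aldehyde may epimerise at C7 or shift its exocyclic alkene into the lactone ring before ring closure. The fallback replaces retentive by invertive esterification; it sets out from compound 18 and comes back at compound 22. The ring closure is run as before and the 8α-hydroxy epimer F10 is isolated. Mitsunobu esterification with 21 (PPh3, DIAD, toluene, 0 °C) inverts C8 and gives 22 directly, so either facial outcome of the allylation feeds the route.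

3. Step 5. Osmylation may not discriminate enough between the two terminal alkenes, and the aldehyde may epimerise at C5 or lose the oxirane by β-elimination during work-up. The fallback differentiates the alkenes by cross-metathesis; it sets out from compound 10 and comes back at compound 12. Cross-metathesis of 10 with 2-methylbut-2-ene (second-generation Grubbs catalyst RuCl2(=CHPh)(H2IMes)(PCy3), neat, rt) should convert only the monosubstituted vinyl group into the isobutenyl compound F11, because the hindered 1,1-disubstituted alkene does not enter metathesis. OsO4/NMO then dihydroxylates the electron-rich trisubstituted alkene much faster than the deactivated allylic benzoate alkene to give the diol F12, and NaIO4 at pH 7 cleaves it to 12.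

Further compounds
F1 | step 14 | (Z)-4-(tert-butyldimethylsilyloxy)-3-iodobut-2-en-1-ol | OC/C=C(\I)CO[Si](C)(C)C(C)(C)C
F2 | step 14 | 3-[(tert-butyldimethylsilyloxy)methyl]hepta-2,6-dien-1-ol, butenyl chain cis to CH2OH | OC/C=C(\CCC=C)CO[Si](C)(C)C(C)(C)C
F3 | step 14 | 3-[(tert-butyldimethylsilyloxy)methyl]hepta-2,6-dienal, butenyl chain cis to CHO | O=C/C=C(\CCC=C)CO[Si](C)(C)C(C)(C)C
F4 | step 14 | trans-4-(hydroxymethyl)-3-methylene-5-(dienyl)dihydrofuran-2(3H)-one, resolved | C=C1C(=O)O[C@H](/C=C(\CCC=C)CO[Si](C)(C)C(C)(C)C)[C@H]1CO
F5 | step 14 | C8 aldehyde of F4 | C=C1C(=O)O[C@H](/C=C(\CCC=C)CO[Si](C)(C)C(C)(C)C)[C@H]1C=O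
F6 | step 14 | C8 carbinol carrying the 2-(chloromethyl)allyl group | C=C1C(=O)O[C@H](/C=C(\CCC=C)CO[Si](C)(C)C(C)(C)C)[C@H]1[C@H](O)CC(=C)CCl
F7 | step 14 | 3-methylbutanoate of F6 | C=C1C(=O)O[C@H](/C=C(\CCC=C)CO[Si](C)(C)C(C)(C)C)[C@H]1[C@H](OC(=O)CC(C)C)CC(=C)CCl
F8 | step 14 | ten-membered 14-chloro-15-silyloxy germacranolide | C=C1C(=O)O[C@@H]2/C=C(/CO[Si](C)(C)C(C)(C)C)CC/C=C(/CCl)C[C@@H](OC(=O)CC(C)C)[C@@H]12
F9 | step 14 | 15-O-tert-butyldimethylsilyl ether of the target | C=C1C(=O)O[C@@H]2/C=C(/CO[Si](C)(C)C(C)(C)C)CC/C=C(/C=O)C[C@@H](OC(=O)CC(C)C)[C@@H]12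
F10 | step 10 | 8α-hydroxy epimer of 20 | C=C1C(=O)O[C@@H]2[C@H]3[C@]4(CO4)CC[C@H]3C(=C)C[C@H](O)[C@@H]12
F11 | step 5 | isobutenyl analogue of 10 (2-methylprop-1-enyl in place of ethenyl) | C1O[C@]12CC[C@@H](C(=C)COC(=O)c3ccccc3)[C@H]2C=C(C)C
F12 | step 5 | diol from the isobutenyl group of F11 | C1O[C@]12CC[C@@H](C(=C)COC(=O)c3ccccc3)[C@H]2C(O)C(C)(C)O
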